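**Plan**

- Retrosynthetic cuts, in order: the C3–Br bond (indole bromination); the N–S bond (sulfonyl protection); the C5–C6 bond together with the C4–H and C7–H bonds, which opens the benzene ring to 2,3-bis(bromoethynyl)-1-(methanesulfonyl)pyrrole; then both C(sp)–Br bonds, the C7≡C6 arm back to a C2 aldehyde, and the C3a–C4 bond back to a pyrrole C3 bromide.
- Enabling feature: the benzene ring C3a–C4–C5–C6–C7–C7a carries its two bromines on the neighbouring atoms C5 and C6, opposite the C3a–C7a fusion bond. The ring is therefore the pyrrole C2=C3 bond plus two Br–C≡C arms (C4≡C5 and C7≡C6).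
- Forward order: the pyrrole ring is present from the start; the C3 alkyne is attached by cross-coupling, the C2 alkyne is made from the aldehyde, and both are capped with bromine. The benzene ring then closes in one thermal step, and N-deprotection and C3 bromination finish the route.
- Stereochemistry: the target has no stereocentre. The 5,6-bromine pattern follows from connectivity and the C3 bromine from the innate reactivity of indole.

Key step: step 6

Remark: 3-bromo-1H-pyrrole-2-carbaldehyde 1 is taken as a purchasable compound. A methanesulfonyl group is used on nitrogen because it gives the C7 radical of the key step no sulfonyl aryl ring to attack.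

**Route**

Step 1
Reactants: 1 3-bromo-1H-pyrrole-2-carbaldehyde; 2 methanesulfonyl chloride
Product: 4 3-bromo-1-(methanesulfonyl)-1H-pyrrole-2-carbaldehyde, via sodium 3-bromo-2-formylpyrrol-1-ide 3 (not isolated)
Conditions: NaH, THF, 0 °C; then MsCl, 0 °C to rt
Reagents that add atoms: methanesulfonyl chloride (2), CS(=O)(=O)Cl
Why: The 2-formyl group makes the N–H acidic, so NaH should give pyrrolide 3, which undergoes N-sulfonylation (nucleophilic substitution at sulfur) and leaves an electron-poor pyrrole suited to the later cross-coupling, bromination and radical steps.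

Step 2
Reactants: 4 3-bromo-1-(methanesulfonyl)-1H-pyrrole-2-carbaldehyde; 5 trimethylsilylacetylene
Product: 6 1-(methanesulfonyl)-3-[(trimethylsilyl)ethynyl]-1H-pyrrole-2-carbaldehyde
Conditions: PdCl2(PPh3)2 (5 mol%), CuI (10 mol%), Et3N, THF, 60 °C, sealed tube
Reagents that add atoms: trimethylsilylacetylene (5), C#C[Si](C)(C)C
Why: Sonogashira coupling, in which the ortho-formyl and N-sulfonyl groups make the C3–Br bond electron-poor enough for oxidative addition to zerovalent palladium, and the silyl cap keeps this alkyne inert until step 5.

Step 3
Reactants: 6 1-(methanesulfonyl)-3-[(trimethylsilyl)ethynyl]-1H-pyrrole-2-carbaldehyde; 7 carbon tetrabromide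
Product: 8 2-(2,2-dibromoethenyl)-1-(methanesulfonyl)-3-[(trimethylsilyl)ethynyl]-1H-pyrrole
Conditions: CBr4, PPh3, CH2Cl2, 0 °C
Reagents that add atoms: carbon tetrabromide (7), BrC(Br)(Br)Br
Why: Ramirez dibromoolefination (the first stage of the Corey–Fuchs sequence), a Wittig-type reaction of the aldehyde with the ylide formed from PPh3 and CBr4 under neutral conditions that should leave the sulfonamide and the silylalkyne untouched.

Step 4
Reactants: 8 2-(2,2-dibromoethenyl)-1-(methanesulfonyl)-3-[(trimethylsilyl)ethynyl]-1H-pyrrole
Product: 9 2-(bromoethynyl)-1-(methanesulfonyl)-3-[(trimethylsilyl)ethynyl]-1H-pyrrole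
Conditions: DBU, MeCN, rt
Reagents that add atoms: none
Why: Base-mediated dehydrobromination (anti E2 loss of the vinylic hydrogen and the bromine trans to it) of a 1,1-dibromoalkene, which should stop at the 1-bromoalkyne because no metal or strong base is present to exchange the remaining bromine.

Step 5
Reactants: 9 2-(bromoethynyl)-1-(methanesulfonyl)-3-[(trimethylsilyl)ethynyl]-1H-pyrrole
Product: 10 2,3-bis(bromoethynyl)-1-(methanesulfonyl)-1H-pyrrole
Conditions: NBS, AgNO3 (20 mol%), acetone, rt, dark; product kept cold and in solution
Reagents that add atoms: N-bromosuccinimide, O=C1CCC(=O)N1Br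
Why: Silver-catalysed desilylative bromination, in which AgNO3 activates the alkynyl–silicon bond and NBS delivers electrophilic bromine to the alkyne carbon, at a temperature where the sulfonyl-deactivated pyrrole ring should not be brominated.

Step 6
Reactants: 10 2,3-bis(bromoethynyl)-1-(methanesulfonyl)-1H-pyrrole
Product: 12 5,6-dibromo-1-(methanesulfonyl)-1H-indole, via 5,6-dibromo-1-(methanesulfonyl)indole-4,7-diyl diradical 11 (not isolated)
Conditions: 1,4-cyclohexadiene/PhCl 1:3, 0.005 M, degassed, sealed steel vessel, 200 °C
Reagents that add atoms: none
Why: The pyrrole C2=C3 bond and the two alkynes make up a (Z)-hex-3-ene-1,5-diyne, and thermal Bergman cycloaromatization joins the two bromine-bearing termini (new C5–C6 bond) to give the σ,σ-diradical 11, whose centres at C4 and C7 each take a hydrogen atom from 1,4-cyclohexadiene, which ends as benzene. The closest known reaction type is the thermal Bergman cyclization of 1,2-bis(bromoethynyl)arenes to 2,3-dibromoarenes in 1,4-cyclohexadiene, and of heteroarene-fused enediynes to benzo-fused heteroarenes. The six-membered ring (C3a, C4, C5, C6, C7, C7a) closes by C1–C6 bonding of the enediyne, a formal 6-endo closure at each alkyne driven by the gain of a benzenoid ring, and no stereocentre is formed. The step needs unimolecular closure to beat radical oligomerization of the bromoalkynes and the C1–C5 (fulvene) mode, which high dilution, a large excess of hydrogen donor and the absence of aryl groups on the termini should secure, while the bromine positions are fixed because the bromines sit on the two atoms that bond. The methanesulfonyl group keeps the pyrrole electron-poor against polymerization and, unlike an arenesulfonyl group, has no aryl ring open to ipso attack by the neighbouring C7 radical. A higher temperature than for benzo-fused substrates is expected because the five-membered ene holds the alkyne termini further apart.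

Step 7
Reactants: 12 5,6-dibromo-1-(methanesulfonyl)-1H-indole
Product: 13 5,6-dibromo-1H-indole
Conditions: NaOH (aq), 1,4-dioxane, 80 °C
Reagents that add atoms: none
Why: Hydroxide cleavage of the N–S bond (sulfonamide hydrolysis), made easy by the dibromoindolide leaving group, in a methanol-free medium so that no alkylating sulfonate ester can form and the aryl bromides stay intact.

Step 8
Reactants: 13 5,6-dibromo-1H-indole
Product: 14 3,5,6-tribromo-1H-indole
Conditions: NBS (1.0 equiv), DMF, 0 °C, dark
Reagents that add atoms: N-bromosuccinimide, O=C1CCC(=O)N1Br
Why: Electrophilic aromatic substitution at C3, the most nucleophilic position of an N–H indole, with one equivalent of NBS, while the benzene ring deactivated by two bromines should not compete.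

**Compound list**

1 | 3-bromo-1H-pyrrole-2-carbaldehyde | O=Cc1[nH]ccc1Br | starting material
2 | methanesulfonyl chloride | CS(=O)(=O)Cl | starting material
3 | sodium 3-bromo-2-formylpyrrol-1-ide | [Na+].O=Cc1[n-]ccc1Br | intermediate (not isolated)
4 | 3-bromo-1-(methanesulfonyl)-1H-pyrrole-2-carbaldehyde | CS(=O)(=O)n1ccc(Br)c1C=O | intermediate
5 | trimethylsilylacetylene | C#C[Si](C)(C)C | starting material
6 | 1-(methanesulfonyl)-3-[(trimethylsilyl)ethynyl]-1H-pyrrole-2-carbaldehyde | CS(=O)(=O)n1ccc(C#C[Si](C)(C)C)c1C=O | intermediate
7 | carbon tetrabromide | BrC(Br)(Br)Br | starting material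
8 | 2-(2,2-dibromoethenyl)-1-(methanesulfonyl)-3-[(trimethylsilyl)ethynyl]-1H-pyrrole | CS(=O)(=O)n1ccc(C#C[Si](C)(C)C)c1C=C(Br)Br | intermediate
9 | 2-(bromoethynyl)-1-(methanesulfonyl)-3-[(trimethylsilyl)ethynyl]-1H-pyrrole | CS(=O)(=O)n1ccc(C#C[Si](C)(C)C)c1C#CBr | intermediate
10 | 2,3-bis(bromoethynyl)-1-(methanesulfonyl)-1H-pyrrole | CS(=O)(=O)n1ccc(C#CBr)c1C#CBr | intermediate
11 | 5,6-dibromo-1-(methanesulfonyl)indole-4,7-diyl diradical | CS(=O)(=O)n1ccc2[c]c(Br)c(Br)[c]c21 | intermediate (not isolated)
12 | 5,6-dibromo-1-(methanesulfonyl)-1H-indole | CS(=O)(=O)n1ccc2cc(Br)c(Br)cc21 | intermediate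
13 | 5,6-dibromo-1H-indole | Brc1cc2cc[nH]c2cc1Br | intermediate
14 | 3,5,6-tribromo-1H-indole | Brc1cc2[nH]cc(Br)c2cc1Br | target

Total step count: 8. Longest linear sequence: 8 steps.

**Steps most likely to fail**

Step 6. At the temperature the pyrrole-fused enediyne needs, ring closure may be slower than radical chain oligomerization and bromine-atom transfer of the bromoalkynes, or the diradical may reopen before it captures hydrogen. The fallback gives up the benzannulation and builds the pyrrole ring on a benzene that already carries both bromines. It sets out from trimethylsilylacetylene 5 and comes back to the route at 13. Purchased 3,4-dibromoaniline F1 would be iodinated with N-iodosuccinimide in AcOH at the only unhindered position ortho to nitrogen, giving 4,5-dibromo-2-iodoaniline F2. Sonogashira coupling of F2 with 5 at the carbon–iodine bond (PdCl2(PPh3)2, CuI, Et3N, rt) would give 4,5-dibromo-2-[(trimethylsilyl)ethynyl]aniline F3. K2CO3 in MeOH would remove silicon to give 4,5-dibromo-2-ethynylaniline F4, and CuI in DMF at 100 °C would close the pyrrole ring by 5-endo-dig hydroamination to 13.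

Step 5. Silicon-to-bromine exchange at the alkynylsilane may be slow next to the second bromoalkyne, so that bromination of the free pyrrole α-position or silver-promoted degradation of the bis(haloalkyne) competes. The fallback brominates a C–H alkyne in place of the C–Si alkyne. It sets out from 9 and comes back at 10. K2CO3 in MeOH/THF at 0 °C would give 2-(bromoethynyl)-3-ethynyl-1-(methanesulfonyl)-1H-pyrrole F5, and NBS with DBU in MeCN at rt, a metal-free bromination of terminal alkynes that is complete within minutes, would give 10.

Step 8. The N–H indole may be brominated a second time at C2, and the free 3-bromoindole may degrade by oxidation or acid during reaction and isolation. The fallback reverses the order of the last two operations. It sets out from 12 and comes back at 14. Br2 in CH2Cl2 at 0 °C would brominate the N-sulfonyl indole at C3 only, giving 3,5,6-tribromo-1-(methanesulfonyl)-1H-indole F6, and aqueous NaOH in 1,4-dioxane would then release 14 under basic conditions, in which 3-bromoindoles are more stable.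

**Further compounds**

F1 | step 6 | 3,4-dibromoaniline | Nc1ccc(Br)c(Br)c1
F2 | step 6 | 4,5-dibromo-2-iodoaniline | Nc1cc(Br)c(Br)cc1I
F3 | step 6 | 4,5-dibromo-2-[(trimethylsilyl)ethynyl]aniline | Nc1cc(Br)c(Br)cc1C#C[Si](C)(C)C
F4 | step 6 | 4,5-dibromo-2-ethynylaniline | Nc1cc(Br)c(Br)cc1C#C
F5 | step 5 | 2-(bromoethynyl)-3-ethynyl-1-(methanesulfonyl)-1H-pyrrole | CS(=O)(=O)n1ccc(C#C)c1C#CBr
F6 | step 8 | 3,5,6-tribromo-1-(methanesulfonyl)-1H-indole | CS(=O)(=O)n1cc(Br)c2cc(Br)c(Br)cc21
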